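The readings stem from a simulated flask for substances that don't exist; noise was put on by code.

- 5 questions are asked of the new flask, and you can meet them with one ledger: where each part of the substrate charged ends up.

| setting | Tuesday's | Wednesday's | flask |
|---|---|---|---|
| substrate | 0.50 mM | 0.50 mM | 0.50 mM |
| partner | 1 equiv | 2.2 equiv | 1.50 equiv |
| second reagent | 1.1 equiv | 1.1 equiv | 1.10 equiv |
| remark | run made earlier | run made earlier |  |
| time |  |  | 6.0 h |

| run | time / h | substrate / % | target / % | side product B / % |
|---|---|---|---|---|
| Tuesday's | 2.00 | 1.3 | 8.1 | 50.0 |
| Tuesday's | 4.00 | 0 | 9.0 | 48.8 |
| Tuesday's | 5.00 | 0 | 9.2 | 48.8 |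
| Tuesday's | 8.00 | 0 | 8.4 | 49.4 |
| Wednesday's | 2.00 | 1.8 | 13.3 | 58.8 |
| Wednesday's | 4.00 | 1.6 | 13.8 | 57.7 |
| Wednesday's | 5.00 | 0 | 14.5 | 61.1 |
| Wednesday's | 8.00 | 0 | 15.8 | 58.6 |

(scatter of a reading: 1 percentage point)

1. which holds at 6.0 h: what has brought the reaction to rest, or that it has not come to rest (the second reagent has run out first / the partner has run out first / it is still moving / all of the substrate has reacted)
2. share of the substrate used up at 6.0 h
3. target at 6.0 h, in percent of the substrate charged
4. side product B at 6.0 h, in percent of the substrate charged
5. side product A at 6.0 h, in percent of the substrate charged

- a species is counted by the substrate in it: one side product B counts as two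
- the reaction counts as stopped when no species that holds the substrate changes by six tenths of a point or more over the second half of the time

- First entry, the substrate: Tuesday's run reads 0% at 4.00 h, and Wednesday's reads 0% at 5.00 h. You can therefore book the charge as products in both runs at 8.00 h.
- Second entry, what was read at that time: Tuesday's run holds 8.4% target and 49.4% side product B, while Wednesday's holds 15.8% and 58.6%.
- Closing entry: side product A has no readings, so the books close on it, at 42.2% of the charge on Tuesday and 25.6% on Wednesday.
- Now join the two ends. Divide the share in target and side product B by the share in side product A, then by the equivalents of partner: Tuesday's run gives 1.37 and Wednesday's 1.32, which agree within the scatter of the readings.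
- Their mean, 1.35, is my carried quantity: the selectivity factor s, the share through target and side product B per share of side product A and per equivalent of partner, with second reagent held at 1.10 equiv.
- The new flask at 1.50 equiv has more partner than Tuesday's run and less than Wednesday's, so I book its substrate as used up by 6.0 h as well. My reckoning then puts those shares at 2.02 to one, which leaves side product A at 33.1%.
- The forecast says: all of the substrate has reacted, with conversion 100%, target 11.5%, side product B 54.5% and side product A 34%, against my 33.1%. Its ground is a ratio running “roughly inverse to partner”.
- The new flask gives: all of the substrate has reacted, with conversion 100%, target 11.2%, side product B 54.9% and side product A 33.9%.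

    substrate + partner → intermediate (k = 13.2 M⁻¹ s⁻¹)
    second reagent + intermediate → target (k = 22.3 M⁻¹ s⁻¹)
    substrate + second reagent → side product A (k = 16.8 M⁻¹ s⁻¹)
    substrate + intermediate → side product B (k = 257 M⁻¹ s⁻¹)

- In the new flask at 6.00 h, the substrate, at 0%, is less than the partner at 74% and less than the second reagent at 59%, each of its own charge, and its books return s as 1.30. Take the same flask with 0.600 equiv of partner: s puts the two shares at 0.807 to one, so side product A should stand at 55.3%. That neighbouring flask gives target 5.73%, side product B 39.6% and side product A 54.7%.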